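**Retrosynthetic overview**

1. Target 29 ⇐ near-neutral removal of two MOM and three TBS ethers from (2S)-flavanone 27 ⇐ C2 epimer pair 26, from which asymmetric transfer hydrogenation removes the (2R)-epimer.
2. 26 ⇐ cationic [4+2] annulation of acylal 22 with ethoxyacetylene 23: ionisation to an aryloxycarbenium ion, bond C2–C3, then the ring-closing bond C4–C4a. Ring C is formed last; rings A and B are preformed aromatics.
3. Enabling feature: ring A of 22 has one unsubstituted carbon, C4a–H, between O1 and the C5 oxygen (a phloroglucinol-type π-nucleophile), and the 2',4',6'-oxygens of ring B stabilise the O1=C2 cation, so C4a=C8a–O1=C2 acts as a cationic 1-oxadiene.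
4. 22 ⇐ ring A phenol 18 + ring B aldehyde 20 + pivaloyl chloride; 18 ⇐ resorcinol by MOM-directed lithiation/prenylation, C–H borylation/oxidation (brings in O1), iodination and Negishi coupling with the zinc reagent from iodide 15.
5. 15 ⇐ (S)-lavandulol 14 ⇐ Evans deconjugative alkylation of imide 11 with prenyl bromide (sets the side-chain stereocentre).

Key step: step 12

Remark: C2 is formed without facial control in step 12 and is fixed in step 13 by catalyst-controlled transfer hydrogenation of the unwanted epimer; the sense of induction in steps 6 and 13 is assigned from the accepted chelated-enolate and transfer-hydrogenation models.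

**Route**

Step 1
Reactants: 1 resorcinol
Product: 2 1,3-bis(methoxymethoxy)benzene
Conditions: NaH, DMF, 0 °C; MOMCl, 0 °C → rt
Reagents that add atoms: chloromethyl methyl ether (MOMCl), COCCl
Why: Williamson etherification of both phenoxides gives the bis-MOM ether whose two acetal oxygens direct the next lithiation to the carbon between them.

Step 2
Reactants: 2 1,3-bis(methoxymethoxy)benzene; 3 prenyl bromide (1-bromo-3-methylbut-2-ene)
Product: 5 1,3-bis(methoxymethoxy)-2-(3-methylbut-2-en-1-yl)benzene, via 2-lithio-1,3-bis(methoxymethoxy)benzene 4 (not isolated)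
Conditions: n-BuLi, THF, 0 °C; then 3, −78 °C → rt
Reagents that add atoms: none
Why: Directed ortho-metalation between the two MOM ethers followed by SN2 alkylation of the aryllithium with the allylic bromide places the prenyl group on the future C6.

Step 3
Reactants: 5 1,3-bis(methoxymethoxy)-2-(3-methylbut-2-en-1-yl)benzene
Product: 7 3,5-bis(methoxymethoxy)-4-(3-methylbut-2-en-1-yl)phenol, via arylboronic pinacol ester 6 (not isolated)
Conditions: [Ir(OMe)(cod)]2 (1.5 mol %), 4,4'-di-tert-butyl-2,2'-bipyridine (3 mol %), B2pin2 (1.0 equiv), THF, 60 °C; then aq. NaOH, 30% H2O2, 0 °C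
Reagents that add atoms: hydrogen peroxide, OO
Why: Sterically governed iridium-catalysed C–H borylation should take the only ring C–H without an ortho substituent (para to the prenyl group), and oxidation of the C–B bond delivers the phenol oxygen that becomes O1.

Step 4
Reactants: 7 3,5-bis(methoxymethoxy)-4-(3-methylbut-2-en-1-yl)phenol
Product: 8 2-iodo-3,5-bis(methoxymethoxy)-4-(3-methylbut-2-en-1-yl)phenol
Conditions: NIS (1.0 equiv), CH2Cl2, −40 °C
Reagents that add atoms: N-iodosuccinimide, O=C1CCC(=O)N1I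
Why: Electrophilic aromatic iodination ortho to the free phenol (the two ortho positions are equivalent) at low temperature, where the activated ring should react before the prenyl olefin.

Step 5
Reactants: 9 (S)-4-benzyloxazolidin-2-one; 10 3-methylbut-2-enoyl chloride
Product: 11 (S)-4-benzyl-3-(3-methylbut-2-enoyl)oxazolidin-2-one
Conditions: n-BuLi, THF, −78 °C; then 10, −78 → 0 °C
Reagents that add atoms: none
Why: N-acylation of the lithiated oxazolidinone attaches the Evans auxiliary to the five-carbon acyl unit.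

Step 6
Reactants: 11 (S)-4-benzyl-3-(3-methylbut-2-enoyl)oxazolidin-2-one; 3 prenyl bromide
Product: 13 (S)-4-benzyl-3-[(2S)-5-methyl-2-(prop-1-en-2-yl)hex-4-enoyl]oxazolidin-2-one, via sodium dienolate 12 (not isolated)
Conditions: NaN(SiMe3)2, THF, −78 °C; then 3, −78 → −40 °C
Reagents that add atoms: none
Why: Evans asymmetric alkylation in its deconjugative form, in which γ-deprotonation gives the chelated (Z)-dienolate and prenyl bromide should enter at the α-carbon anti to the benzyl group, setting the lavandulyl stereocentre as (2S) while the double bond moves into the isopropenyl position.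

Step 7
Reactants: 13 (S)-4-benzyl-3-[(2S)-5-methyl-2-(prop-1-en-2-yl)hex-4-enoyl]oxazolidin-2-one
Product: 14 (S)-lavandulol [(2S)-5-methyl-2-(prop-1-en-2-yl)hex-4-en-1-ol]
Conditions: LiBH4, H2O (1.1 equiv), Et2O, 0 °C
Reagents that add atoms: none
Why: Reductive cleavage of the imide releases the primary alcohol without touching the α-stereocentre and returns the auxiliary.

Step 8
Reactants: 14 (S)-lavandulol
Product: 15 (S)-lavandulyl iodide [(3S)-3-(iodomethyl)-2,6-dimethylhepta-1,5-diene]
Conditions: I2, PPh3, imidazole, CH2Cl2, 0 °C → rt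
Reagents that add atoms: iodine, II
Why: Appel iodination converts the primary alcohol into the iodide by SN2 displacement at CH2, one carbon away from the stereocentre.

Step 9
Reactants: 15 (S)-lavandulyl iodide; 8 2-iodo-3,5-bis(methoxymethoxy)-4-(3-methylbut-2-en-1-yl)phenol
Product: 18 3,5-bis(methoxymethoxy)-2-[(2R)-5-methyl-2-(prop-1-en-2-yl)hex-4-en-1-yl]-4-(3-methylbut-2-en-1-yl)phenol, via lavandulyllithium 16 (not isolated), via lavandulylzinc chloride 17 (not isolated)
Conditions: 15, t-BuLi (2.1 equiv), Et2O/pentane, −78 °C; ZnCl2 in THF, −78 °C → rt; then sodium salt of 8 (NaH, THF, 0 °C), Pd(OAc)2 (3 mol %), SPhos (6 mol %), THF, 40 °C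
Reagents that add atoms: none
Why: Iodine–lithium exchange and transmetalation give a primary alkylzinc whose stereocentre is not involved, and Negishi cross-coupling (SPhos limits β-hydride elimination and tolerates the phenoxide) attaches the lavandulyl group to the future C8.

Step 10
Reactants: 19 2,4,6-trihydroxybenzaldehyde
Product: 20 2,4,6-tris(tert-butyldimethylsilyloxy)benzaldehyde
Conditions: TBSCl, imidazole, DMF, 40 °C
Reagents that add atoms: tert-butyldimethylsilyl chloride (TBSCl), CC(C)(C)[Si](C)(C)Cl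
Why: Silylation of all three phenols gives donor groups that are not acetals, are poor oxygen nucleophiles toward the cation of step 12 and leave under fluoride at the end.

Step 11
Reactants: 20 2,4,6-tris(tert-butyldimethylsilyloxy)benzaldehyde; 18 ring A phenol
Product: 22 mixed acylal [ring A aryloxy][2,4,6-tris(tert-butyldimethylsilyloxy)phenyl]methyl pivalate (both configurations at the acetal carbon), via chloro(aryl)methyl pivalate 21 (not isolated)
Conditions: 20, PivCl (1.0 equiv), ZnCl2 (2 mol %), CH2Cl2, 0 °C → rt; then added to the sodium salt of 18 (NaH, DMF, 0 °C) at −40 → 0 °C; filtration through Et3N-deactivated silica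
Reagents that add atoms: pivaloyl chloride, CC(C)(C)C(=O)Cl
Why: Addition of the acyl chloride across the aldehyde gives an α-chloroalkyl ester that O-alkylates the phenoxide (acyloxyalkyl ether formation, as with chloromethyl pivalate), and the new acetal stereocentre is inconsequential because it is ionised in step 12.

Step 12
Reactants: 22 mixed acylal; 23 ethoxyacetylene
Product: 26 5,7-bis(methoxymethoxy)-8-[(2R)-5-methyl-2-(prop-1-en-2-yl)hex-4-en-1-yl]-6-(3-methylbut-2-en-1-yl)-2-[2,4,6-tris(tert-butyldimethylsilyloxy)phenyl]chroman-4-one (C2 epimer pair), via aryloxycarbenium ion 24 (not isolated), via 4-ethoxy-2H-chromene 25 (not isolated)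
Conditions: 23 (3 equiv), BF3·OEt2 (0.2 equiv), 4 Å molecular sieves, CH2Cl2, −78 → −40 °C; then 5% aq. oxalic acid, THF, 0 °C
Reagents that add atoms: water, O
Why: Proposed new method: BF3 removes pivalate from 22 to give the aryloxycarbenium ion 24 (a cationic 1-oxadiene, C4a=C8a–O1=C2); the terminal carbon of the ynol ether adds to C2 (bond C2–C3), the resulting ethoxy-stabilised ketenium carbon C4 is attacked by C4a, which closes ring C through the C4–C4a bond, and loss of the proton gives enol ether 25, which mild acid hydrolyses to the C4 ketone. The closest known reaction types are the oxa-Povarov annulation of aryloxycarbenium ions with alkenes to chromans, Povarov annulations of N-aryl iminium ions with alkynes, and Friedel–Crafts capture of ketenium and keteniminium ions by tethered arenes; an ynol ether has not been shown as the two-carbon partner of an aryloxycarbenium ion. The only ring closed is the pyran ring C, by a 6-exo-dig Friedel–Crafts attack on the exocyclic C4=O+ bond of the ketenium ion, so the whole event is a stepwise cationic [4+2] cycloaddition. C2 is created on a planar cation far from the lavandulyl centre, so no control is expected and 26 should form as a pair of C2 epimers in similar amounts, which step 13 resolves. The step needs chemoselectivity for the ynol ether over the prenyl and isopropenyl olefins and ring closure at carbon instead of oxygen: the trioxygenated ring B makes 24 a stabilised and therefore selective electrophile, the silyl ethers of ring B are poor oxygen nucleophiles, and C4a is the only unsubstituted ring A carbon, so the placement of prenyl at C6 and lavandulyl at C8 cannot be scrambled.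

Step 13
Reactants: 26 protected flavanone (C2 epimer pair)
Product: 27 (2S)-5,7-bis(methoxymethoxy)-8-[(2R)-5-methyl-2-(prop-1-en-2-yl)hex-4-en-1-yl]-6-(3-methylbut-2-en-1-yl)-2-[2,4,6-tris(tert-butyldimethylsilyloxy)phenyl]chroman-4-one
Conditions: RuCl[(R,R)-TsDPEN](p-cymene) (1 mol %), HCO2H/Et3N (5:2), EtOAc, 25 °C, stopped at about 55% conversion; chromatography
Reagents that add atoms: none
Why: Noyori asymmetric transfer hydrogenation used as a kinetic resolution of flavanones, in which the (R,R)-catalyst should deliver hydride to the (2R)-epimer anti to its 2-aryl group to give the cis-(2R,4R)-flavan-4-ol much faster than it reduces the (2S)-epimer, so the recovered ketone 27 carries C2 as (S) by catalyst control.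

Step 14
Reactants: 27 (2S)-protected flavanone
Product: 29 (2S)-5,7-dihydroxy-8-[(2R)-5-methyl-2-(prop-1-en-2-yl)hex-4-en-1-yl]-6-(3-methylbut-2-en-1-yl)-2-(2,4,6-trihydroxyphenyl)chroman-4-one (CNP0163831.1), via bis(trimethylsilyl) ether 28 (not isolated)
Conditions: TMSOTf, 2,2'-bipyridyl, CH2Cl2, 0 °C → rt; then KHF2, MeOH, rt
Reagents that add atoms: none
Why: The TMSOTf–bipyridyl complex converts the two aryl MOM ethers into aryl TMS ethers without free acid and bifluoride then removes all five silyl groups, conditions chosen to avoid acid- or base-induced opening of the C2–O1 bond, which would epimerise C2.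

**Compound list**

1 | resorcinol | Oc1cccc(O)c1 | starting material
2 | 1,3-bis(methoxymethoxy)benzene | COCOc1cccc(OCOC)c1 | intermediate
3 | prenyl bromide (1-bromo-3-methylbut-2-ene) | CC(C)=CCBr | starting material
4 | 2-lithio-1,3-bis(methoxymethoxy)benzene | [Li]c1c(OCOC)cccc1OCOC | intermediate
5 | 1,3-bis(methoxymethoxy)-2-(3-methylbut-2-en-1-yl)benzene | COCOc1cccc(OCOC)c1CC=C(C)C | intermediate
6 | 2-[3,5-bis(methoxymethoxy)-4-(3-methylbut-2-en-1-yl)phenyl]-4,4,5,5-tetramethyl-1,3,2-dioxaborolane | COCOc1cc(B2OC(C)(C)C(C)(C)O2)cc(OCOC)c1CC=C(C)C | intermediate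
7 | 3,5-bis(methoxymethoxy)-4-(3-methylbut-2-en-1-yl)phenol | COCOc1cc(O)cc(OCOC)c1CC=C(C)C | intermediate
8 | 2-iodo-3,5-bis(methoxymethoxy)-4-(3-methylbut-2-en-1-yl)phenol | COCOc1cc(O)c(I)c(OCOC)c1CC=C(C)C | intermediate
9 | (S)-4-benzyloxazolidin-2-one | O=C1N[C@@H](Cc2ccccc2)CO1 | starting material
10 | 3-methylbut-2-enoyl chloride | CC(C)=CC(=O)Cl | starting material
11 | (S)-4-benzyl-3-(3-methylbut-2-enoyl)oxazolidin-2-one | CC(C)=CC(=O)N1[C@@H](Cc2ccccc2)COC1=O | intermediate
12 | sodium (Z)-dienolate of 11 | [Na+].C=C(C)/C=C(\[O-])N1[C@@H](Cc2ccccc2)COC1=O | intermediate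
13 | (S)-4-benzyl-3-[(2S)-5-methyl-2-(prop-1-en-2-yl)hex-4-enoyl]oxazolidin-2-one | C=C(C)[C@H](CC=C(C)C)C(=O)N1[C@@H](Cc2ccccc2)COC1=O | intermediate
14 | (S)-lavandulol, (2S)-5-methyl-2-(prop-1-en-2-yl)hex-4-en-1-ol | C=C(C)[C@H](CC=C(C)C)CO | intermediate
15 | (S)-lavandulyl iodide, (3S)-3-(iodomethyl)-2,6-dimethylhepta-1,5-diene | C=C(C)[C@H](CC=C(C)C)CI | intermediate
16 | lavandulyllithium (from 15, configuration unchanged) | C=C(C)[C@H](CC=C(C)C)C[Li] | intermediate
17 | lavandulylzinc chloride (configuration unchanged) | C=C(C)[C@H](CC=C(C)C)C[Zn]Cl | intermediate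
18 | 3,5-bis(methoxymethoxy)-2-[(2R)-5-methyl-2-(prop-1-en-2-yl)hex-4-en-1-yl]-4-(3-methylbut-2-en-1-yl)phenol (ring A phenol) | C=C(C)[C@H](CC=C(C)C)Cc1c(O)cc(OCOC)c(CC=C(C)C)c1OCOC | intermediate
19 | 2,4,6-trihydroxybenzaldehyde | O=Cc1c(O)cc(O)cc1O | starting material
20 | 2,4,6-tris(tert-butyldimethylsilyloxy)benzaldehyde | O=Cc1c(O[Si](C)(C)C(C)(C)C)cc(O[Si](C)(C)C(C)(C)C)cc1O[Si](C)(C)C(C)(C)C | intermediate
21 | chloro[2,4,6-tris(tert-butyldimethylsilyloxy)phenyl]methyl pivalate (racemic) | CC(C)(C)C(=O)OC(Cl)c1c(O[Si](C)(C)C(C)(C)C)cc(O[Si](C)(C)C(C)(C)C)cc1O[Si](C)(C)C(C)(C)C | intermediate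
22 | {3,5-bis(methoxymethoxy)-2-[(2R)-5-methyl-2-(prop-1-en-2-yl)hex-4-en-1-yl]-4-(3-methylbut-2-en-1-yl)phenoxy}[2,4,6-tris(tert-butyldimethylsilyloxy)phenyl]methyl pivalate (both configurations at the acetal carbon) | C=C(C)[C@H](CC=C(C)C)Cc1c(OC(OC(=O)C(C)(C)C)c2c(O[Si](C)(C)C(C)(C)C)cc(O[Si](C)(C)C(C)(C)C)cc2O[Si](C)(C)C(C)(C)C)cc(OCOC)c(CC=C(C)C)c1OCOC | intermediate
23 | ethoxyacetylene (ethoxyethyne) | C#COCC | starting material
24 | aryloxycarbenium ion from 22, as its pivalate–BF3 ion pair | C=C(C)[C@H](CC=C(C)C)Cc1c([O+]=Cc2c(O[Si](C)(C)C(C)(C)C)cc(O[Si](C)(C)C(C)(C)C)cc2O[Si](C)(C)C(C)(C)C)cc(OCOC)c(CC=C(C)C)c1OCOC.CC(C)(C)C(=O)O[B-](F)(F)F | intermediate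
25 | 4-ethoxy-5,7-bis(methoxymethoxy)-8-[(2R)-5-methyl-2-(prop-1-en-2-yl)hex-4-en-1-yl]-6-(3-methylbut-2-en-1-yl)-2-[2,4,6-tris(tert-butyldimethylsilyloxy)phenyl]-2H-chromene (C2 epimer pair) | C=C(C)[C@H](CC=C(C)C)Cc1c(OCOC)c(CC=C(C)C)c(OCOC)c2c1OC(c1c(O[Si](C)(C)C(C)(C)C)cc(O[Si](C)(C)C(C)(C)C)cc1O[Si](C)(C)C(C)(C)C)C=C2OCC | intermediate
26 | 5,7-bis(methoxymethoxy)-8-[(2R)-5-methyl-2-(prop-1-en-2-yl)hex-4-en-1-yl]-6-(3-methylbut-2-en-1-yl)-2-[2,4,6-tris(tert-butyldimethylsilyloxy)phenyl]chroman-4-one (C2 epimer pair) | C=C(C)[C@H](CC=C(C)C)Cc1c(OCOC)c(CC=C(C)C)c(OCOC)c2c1OC(c1c(O[Si](C)(C)C(C)(C)C)cc(O[Si](C)(C)C(C)(C)C)cc1O[Si](C)(C)C(C)(C)C)CC2=O | intermediate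
27 | (2S)-epimer of 26 | C=C(C)[C@H](CC=C(C)C)Cc1c(OCOC)c(CC=C(C)C)c(OCOC)c2c1O[C@H](c1c(O[Si](C)(C)C(C)(C)C)cc(O[Si](C)(C)C(C)(C)C)cc1O[Si](C)(C)C(C)(C)C)CC2=O | intermediate
28 | (2S)-5,7-bis(trimethylsilyloxy) analogue of 27 (MOM replaced by TMS) | C=C(C)[C@H](CC=C(C)C)Cc1c(O[Si](C)(C)C)c(CC=C(C)C)c(O[Si](C)(C)C)c2c1O[C@H](c1c(O[Si](C)(C)C(C)(C)C)cc(O[Si](C)(C)C(C)(C)C)cc1O[Si](C)(C)C(C)(C)C)CC2=O | intermediate
29 | (2S)-5,7-dihydroxy-8-[(2R)-5-methyl-2-(prop-1-en-2-yl)hex-4-en-1-yl]-6-(3-methylbut-2-en-1-yl)-2-(2,4,6-trihydroxyphenyl)chroman-4-one (CNP0163831.1) | C=C(C)[C@H](CC=C(C)C)Cc1c(O)c(CC=C(C)C)c(O)c2c1O[C@H](c1c(O)cc(O)cc1O)CC2=O | target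

**Step count and risks**

Total steps: 14. Longest linear sequence: 9 steps (1–4, 9, 11–14; the lavandulyl branch 5–9, 11–14 is equally long).

Steps most likely to fail:

1. Step 12 (Proposed new method). The ketenium intermediate may be intercepted by an oxygen nucleophile before C4a attacks (pivalate, or O1 with acetal–alkyne metathesis to an aryl cinnamate), or cation 24 may oligomerise by intermolecular Friedel–Crafts attack. The fallback uses known chemistry and sets out from 22. Mukaiyama-type addition of 1,1-bis(trimethylsilyloxy)ethene to the same cation (BF3·OEt2, CH2Cl2, −78 °C) should give, after aqueous work-up, 3-(ring A aryloxy)-3-[2,4,6-tris(tert-butyldimethylsilyloxy)phenyl]propanoic acid F1 as the epimer pair. Intramolecular Friedel–Crafts acylation through the mixed trifluoroacetic anhydride ((CF3CO)2O, CH2Cl2, −20 °C), a standard closure of 3-aryloxypropanoic acids on activated rings, then closes ring C at C4a and comes back to the route at 26.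

2. Step 11. The α-chloro ester 21 may transfer its acyl group to the phenoxide (O-pivaloylation with return of aldehyde 20), the ambident phenoxide may be alkylated at C4a, and the acylal may ionise on isolation. The fallback sets out from 20 and 18 and replaces the acylal by a benzotriazole N,O-acetal. Aldehyde 20, 1H-benzotriazole and SOCl2 (CH2Cl2, 0 °C) should give 1-{chloro[2,4,6-tris(tert-butyldimethylsilyloxy)phenyl]methyl}-1H-benzotriazole F2. The sodium salt of 18 (NaH, DMF) displaces chloride to give 1-{[ring A aryloxy][2,4,6-tris(tert-butyldimethylsilyloxy)phenyl]methyl}-1H-benzotriazole F3, which should survive chromatography. Ionisation of F3 with ZnBr2 in the presence of 23, otherwise as in step 12, expels benzotriazole in place of pivalate and comes back to the route at 26.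

3. Step 13. The two C2 epimers may be reduced at similar rates because the bulky 2',6'-bis(silyloxy)aryl group slows hydride delivery to both, leaving incomplete enrichment. The fallback sets out from 26: the epimers are diastereomers through the lavandulyl centre and are separated by preparative HPLC (on a chiral stationary phase if needed), which comes back to the route at 27. The fallback makes no new compound: none F0.

Further compounds
F1 | step 12 | 3-{3,5-bis(methoxymethoxy)-2-[(2R)-5-methyl-2-(prop-1-en-2-yl)hex-4-en-1-yl]-4-(3-methylbut-2-en-1-yl)phenoxy}-3-[2,4,6-tris(tert-butyldimethylsilyloxy)phenyl]propanoic acid (C3 epimer pair) | C=C(C)[C@H](CC=C(C)C)Cc1c(OC(CC(=O)O)c2c(O[Si](C)(C)C(C)(C)C)cc(O[Si](C)(C)C(C)(C)C)cc2O[Si](C)(C)C(C)(C)C)cc(OCOC)c(CC=C(C)C)c1OCOC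
F2 | step 11 | 1-{chloro[2,4,6-tris(tert-butyldimethylsilyloxy)phenyl]methyl}-1H-benzotriazole (racemic) | ClC(c1c(O[Si](C)(C)C(C)(C)C)cc(O[Si](C)(C)C(C)(C)C)cc1O[Si](C)(C)C(C)(C)C)n1nnc2ccccc12
F3 | step 11 | 1-{{3,5-bis(methoxymethoxy)-2-[(2R)-5-methyl-2-(prop-1-en-2-yl)hex-4-en-1-yl]-4-(3-methylbut-2-en-1-yl)phenoxy}[2,4,6-tris(tert-butyldimethylsilyloxy)phenyl]methyl}-1H-benzotriazole (both configurations at the acetal carbon) | C=C(C)[C@H](CC=C(C)C)Cc1c(OC(c2c(O[Si](C)(C)C(C)(C)C)cc(O[Si](C)(C)C(C)(C)C)cc2O[Si](C)(C)C(C)(C)C)n2nnc3ccccc23)cc(OCOC)c(CC=C(C)C)c1OCOC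
F0 | step 13 | none | none
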